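**Retrosynthetic overview** (elemane numbering: C10 quaternary, C5 CH–isopropenyl, C6 lactone CH–O, C7, C8 CH–O-acyl, C11 lactone CH–CH3, C15 CH2OH)
1. Target 29 ⇒ C8 ester cleavage to lactone alcohol 20 plus acid 26; the C15–OH comes from a late allylic oxidation.
2. Lactone 19 ⇒ acyclic aldehyde–enoate 16: SmI2 ketyl–olefin cyclisation/lactonisation makes the C6–C7 and O–C12 bonds and sets C6, C7 and C11.
3. 16 ⇒ acid 14 ⇒ allyl ester 12: enantioselective Ireland–Claisen makes the C5–C10 bond and sets C5 and C10.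
4. 12 ⇒ (R)-hex-1-en-5-yn-3-ol 5 (C8 from Sharpless kinetic resolution) by carboalumination, cross-metathesis and esterification.
5. Ring order: no ring exists before step 9; the cyclohexane and the γ-lactone form together in step 9.

Assumption: the (S,S)-bromoborane with E(O)-enolisation (Et3N, toluene–hexane) is taken to give (2R,3R)-14; if the first run shows the opposite facial sense, the (R,R)-reagent is used with no other change.

**Step 1**
Reactants: 1 acrolein; 2 propargyl bromide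
Product: 4 rac-hex-1-en-5-yn-3-ol, via allenylzinc bromide 3 (not isolated)
Conditions: Zn dust, THF, 0 °C; 1 M HCl work-up
Reagents that add atoms: none
Why: Barbier propargylation, in which the allenylzinc formed in the flask adds 1,2 to the enal by SE2' to give the racemic homopropargylic alcohol.

**Step 2**
Reactants: 4 rac-hex-1-en-5-yn-3-ol
Product: 5 (3R)-hex-1-en-5-yn-3-ol
Conditions: Ti(Oi-Pr)4 (10 mol %), L-(+)-DIPT (15 mol %), t-BuOOH (0.6 equiv), 4 Å MS, CH2Cl2, −20 °C
Reagents that add atoms: none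
Why: Sharpless kinetic resolution, in which L-(+)-tartrate epoxidises the (S)-allylic alcohol fast and leaves the (R)-alcohol (the C8 stereocentre) in high ee.

**Step 3**
Reactants: 5 (3R)-hex-1-en-5-yn-3-ol
Product: 7 (2E,5R)-3-methylhepta-2,6-diene-1,5-diol, via alkenylalane 6 (not isolated)
Conditions: AlMe3 (4 equiv), Cp2ZrCl2 (25 mol %), CH2Cl2, 0 → 23 °C; n-BuLi, THF, −78 °C; (CH2O)n, 23 °C; aq. HCl
Reagents that add atoms: trimethylaluminium C[Al](C)C; formaldehyde (from paraformaldehyde) C=O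
Why: Negishi Zr-catalysed carboalumination adds Me and Al syn across the alkyne (Me on the internal carbon) and the alanate is hydroxymethylated with retention, giving the E-trisubstituted allylic alcohol.

**Step 4**
Reactants: 7 (2E,5R)-3-methylhepta-2,6-diene-1,5-diol; 8 methyl methacrylate
Product: 9 methyl (2E,4R,6E)-4,8-dihydroxy-2,6-dimethylocta-2,6-dienoate
Conditions: Hoveyda–Grubbs II (5 mol %), 8 (10 equiv), CH2Cl2, 40 °C
Reagents that add atoms: none
Why: Olefin cross-metathesis, in which only the monosubstituted vinyl carbinol alkene reacts and gives the thermodynamic E-trisubstituted enoate with loss of ethene.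

**Step 5**
Reactants: 9 methyl (2E,4R,6E)-4,8-dihydroxy-2,6-dimethylocta-2,6-dienoate; 10 3-methylbut-3-enoic acid
Product: 11 methyl (2E,4R,6E)-4-hydroxy-2,6-dimethyl-8-[(3-methylbut-3-enoyl)oxy]octa-2,6-dienoate
Conditions: DCC, DMAP (5 mol %), CH2Cl2, −20 °C
Reagents that add atoms: none
Why: Steglich esterification, selective for the primary allylic hydroxyl over the hindered, electron-poor secondary γ-hydroxy-enoate hydroxyl.

**Step 6**
Reactants: 11 methyl (2E,4R,6E)-4-hydroxy-2,6-dimethyl-8-[(3-methylbut-3-enoyl)oxy]octa-2,6-dienoate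
Product: 12 methyl (2E,4R,6E)-4-[(tert-butyldimethylsilyl)oxy]-2,6-dimethyl-8-[(3-methylbut-3-enoyl)oxy]octa-2,6-dienoate
Conditions: TBSCl, imidazole, DMF, 23 °C
Reagents that add atoms: tert-butyldimethylsilyl chloride CC(C)(C)[Si](C)(C)Cl
Why: Silyl ether protection of the C8 hydroxyl, so that it is inert to the boron reagent, the hydride and SmI2 and cannot compete in the later lactonisation.

**Step 7**
Reactants: 12 methyl (2E,4R,6E)-4-[(tert-butyldimethylsilyl)oxy]-2,6-dimethyl-8-[(3-methylbut-3-enoyl)oxy]octa-2,6-dienoate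
Product: 14 (2R,3R,5R,6E)-5-[(tert-butyldimethylsilyl)oxy]-3-ethenyl-8-methoxy-3,7-dimethyl-8-oxo-2-(prop-1-en-2-yl)oct-6-enoic acid, via boron dienolate 13 (not isolated)
Conditions: pre-formed (4S,5S)-2-bromo-1,3-bis[3,5-bis(trifluoromethyl)phenylsulfonyl]-4,5-diphenyl-1,3,2-diazaborolidine (1.5 equiv), Et3N, toluene/hexane, −78 → 4 °C; aq. work-up
Reagents that add atoms: none
Why: Enantioselective Ireland–Claisen rearrangement via a chiral boron enolate, in which the E(O) dienolate and the E-trisubstituted allyl unit react through a chair that sets C5 and C10 together while the diazaborolidine shields one enolate face and fixes the absolute configuration.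

**Step 8**
Reactants: 14 (2R,3R,5R,6E)-5-[(tert-butyldimethylsilyl)oxy]-3-ethenyl-8-methoxy-3,7-dimethyl-8-oxo-2-(prop-1-en-2-yl)oct-6-enoic acid
Product: 16 methyl (2E,4R,6R,7R)-4-[(tert-butyldimethylsilyl)oxy]-6-ethenyl-7-formyl-2,6,8-trimethylnona-2,8-dienoate, via acid chloride 15 (not isolated)
Conditions: 1-chloro-N,N,2-trimethylprop-1-en-1-amine, CH2Cl2, 0 °C; LiAlH(Ot-Bu)3, THF, −78 °C
Reagents that add atoms: none
Why: Neutral acid chloride formation (Ghosez reagent) followed by Brown LiAlH(Ot-Bu)3 reduction stops at the aldehyde and leaves the enoate, the silyl ether and the α-stereocentre untouched.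

**Step 9** (key step)
Reactants: 16 methyl (2E,4R,6R,7R)-4-[(tert-butyldimethylsilyl)oxy]-6-ethenyl-7-formyl-2,6,8-trimethylnona-2,8-dienoate
Product: 19 (3R,3aR,4R,6R,7R,7aS)-4-[(tert-butyldimethylsilyl)oxy]-6-ethenyl-3,6-dimethyl-7-(prop-1-en-2-yl)hexahydro-1-benzofuran-2(3H)-one, via hydroxy ester 17 (not isolated), via C11-epimeric lactones 18 (not isolated)
Conditions: SmI2 (2.5 equiv), MeOH (5 equiv), THF, −78 → 0 °C; t-BuOK (3 equiv), 0 → 23 °C; AcOH
Reagents that add atoms: none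
Why: SmI2 ketyl–olefin radical cyclisation (6-exo-trig) with radical–polar crossover and lactonisation, in which the ketyl adds to the E-enoate through a chair with isopropenyl, vinyl and OTBS equatorial and the ketyl oxygen equatorial (anti to the enoate, away from the axial C10 methyl) so that C6 and C7 are set trans-diequatorial, the C6 alkoxide closes the trans γ-lactone, and t-BuOK equilibration converts the C11 epimers to the more stable one with the methyl anti to C8.

**Step 10**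
Reactants: 19 (3R,3aR,4R,6R,7R,7aS)-4-[(tert-butyldimethylsilyl)oxy]-6-ethenyl-3,6-dimethyl-7-(prop-1-en-2-yl)hexahydro-1-benzofuran-2(3H)-one
Product: 20 (3R,3aS,4R,6R,7R,7aS)-6-ethenyl-4-hydroxy-3,6-dimethyl-7-(prop-1-en-2-yl)hexahydro-1-benzofuran-2(3H)-one
Conditions: HF·pyridine, THF/pyridine, 0 → 23 °C
Reagents that add atoms: none
Why: Fluoride desilylation under non-basic conditions frees the C8 hydroxyl without forming an alkoxide that could translactonise to the 8,12-olide.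

**Step 11**
Reactants: 21 methyl 2-[(4S)-2,2-dimethyl-1,3-dioxolan-4-yl]acetate
Product: 25 methyl 2-[(4S)-2,2-dimethyl-1,3-dioxolan-4-yl]prop-2-enoate, via lithium enolate 22 (not isolated), via Mannich base 23 (not isolated), via ammonium iodide 24 (not isolated)
Conditions: LDA, THF, −78 °C; CH2=NMe2+ I−, −78 → 0 °C; MeI, MeOH, 23 °C; NaHCO3, CH2Cl2/H2O
Reagents that add atoms: Eschenmoser's salt C=[N+](C)C.[I-]
Why: Eschenmoser α-methylenation (Mannich reaction, N-quaternisation, E1cB elimination), run at −78 °C so that the β-alkoxy enolate does not eliminate and the dioxolane stereocentre, which is never deprotonated, is kept.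

**Step 12**
Reactants: 25 methyl 2-[(4S)-2,2-dimethyl-1,3-dioxolan-4-yl]prop-2-enoate
Product: 26 2-[(4S)-2,2-dimethyl-1,3-dioxolan-4-yl]prop-2-enoic acid
Conditions: LiOH, THF/H2O, 0 °C; 1 M HCl to pH 3, 0 °C
Reagents that add atoms: lithium hydroxide [Li+].[OH-]
Why: Ester saponification, with cold and brief acidification so that the acetonide survives.

**Step 13**
Reactants: 20 (3R,3aS,4R,6R,7R,7aS)-6-ethenyl-4-hydroxy-3,6-dimethyl-7-(prop-1-en-2-yl)hexahydro-1-benzofuran-2(3H)-one; 26 2-[(4S)-2,2-dimethyl-1,3-dioxolan-4-yl]prop-2-enoic acid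
Product: 27 (3R,3aS,4R,6R,7R,7aS)-6-ethenyl-3,6-dimethyl-2-oxo-7-(prop-1-en-2-yl)octahydro-1-benzofuran-4-yl 2-[(4S)-2,2-dimethyl-1,3-dioxolan-4-yl]prop-2-enoate
Conditions: DCC, DMAP, CH2Cl2, 0 → 23 °C
Reagents that add atoms: none
Why: Steglich esterification of the equatorial C8 hydroxyl, which touches no stereocentre.

**Step 14**
Reactants: 27 (3R,3aS,4R,6R,7R,7aS)-6-ethenyl-3,6-dimethyl-2-oxo-7-(prop-1-en-2-yl)octahydro-1-benzofuran-4-yl 2-[(4S)-2,2-dimethyl-1,3-dioxolan-4-yl]prop-2-enoate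
Product: 28 (3R,3aS,4R,6R,7S,7aS)-6-ethenyl-7-(3-hydroxyprop-1-en-2-yl)-3,6-dimethyl-2-oxooctahydro-1-benzofuran-4-yl 2-[(4S)-2,2-dimethyl-1,3-dioxolan-4-yl]prop-2-enoate
Conditions: SeO2 (0.5 equiv), t-BuOOH (3 equiv), CH2Cl2, 23 °C
Reagents that add atoms: selenium dioxide O=[Se]=O; tert-butyl hydroperoxide CC(C)(C)OO
Why: Sharpless catalytic SeO2 allylic oxidation (ene reaction, then [2,3]-shift) at the only allylic methyl of an electron-rich alkene (C15), since the vinyl group has no allylic hydrogen and the acrylate alkene is too electron-poor.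

**Step 15**
Reactants: 28 (3R,3aS,4R,6R,7S,7aS)-6-ethenyl-7-(3-hydroxyprop-1-en-2-yl)-3,6-dimethyl-2-oxooctahydro-1-benzofuran-4-yl 2-[(4S)-2,2-dimethyl-1,3-dioxolan-4-yl]prop-2-enoate
Product: 29 (3R,3aS,4R,6R,7S,7aS)-6-ethenyl-7-(3-hydroxyprop-1-en-2-yl)-3,6-dimethyl-2-oxooctahydro-1-benzofuran-4-yl (3S)-3,4-dihydroxy-2-methylidenebutanoate (target)
Conditions: AcOH/H2O (4:1), 40 °C
Reagents that add atoms: none
Why: Acid-catalysed acetal hydrolysis releases the side-chain diol without touching the esters, the lactone or any stereocentre.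

**Compound list**
1 | acrolein | C=CC=O | starting material
2 | propargyl bromide | C#CCBr | starting material
3 | allenylzinc bromide | C=C=C[Zn]Br | intermediate
4 | rac-hex-1-en-5-yn-3-ol | C#CCC(O)C=C | intermediate
5 | (3R)-hex-1-en-5-yn-3-ol | C#CC[C@@H](O)C=C | intermediate
6 | (E)-alkenyl(dimethyl)alane, O-dimethylaluminium alkoxide, from 5 | C[Al](C)/C=C(\C)C[C@@H](O[Al](C)C)C=C | intermediate
7 | (2E,5R)-3-methylhepta-2,6-diene-1,5-diol | OC/C=C(\C)C[C@@H](O)C=C | intermediate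
8 | methyl methacrylate | C=C(C)C(=O)OC | starting material
9 | methyl (2E,4R,6E)-4,8-dihydroxy-2,6-dimethylocta-2,6-dienoate | OC/C=C(\C)C[C@@H](O)/C=C(\C)C(=O)OC | intermediate
10 | 3-methylbut-3-enoic acid | C=C(C)CC(=O)O | starting material
11 | methyl (2E,4R,6E)-4-hydroxy-2,6-dimethyl-8-[(3-methylbut-3-enoyl)oxy]octa-2,6-dienoate | C=C(C)CC(=O)OC/C=C(\C)C[C@@H](O)/C=C(\C)C(=O)OC | intermediate
12 | methyl (2E,4R,6E)-4-[(tert-butyldimethylsilyl)oxy]-2,6-dimethyl-8-[(3-methylbut-3-enoyl)oxy]octa-2,6-dienoate | C=C(C)CC(=O)OC/C=C(\C)C[C@@H](O[Si](C)(C)C(C)(C)C)/C=C(\C)C(=O)OC | intermediate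
13 | E(O) boron dienolate of 12 carrying the (4S,5S)-diazaborolidin-2-yl group on oxygen | C=C(C)/C=C(\OC/C=C(\C)C[C@@H](O[Si](C)(C)C(C)(C)C)/C=C(\C)C(=O)OC)OB1N(S(=O)(=O)c2cc(cc(c2)C(F)(F)F)C(F)(F)F)[C@@H](c2ccccc2)[C@H](c2ccccc2)N1S(=O)(=O)c1cc(cc(c1)C(F)(F)F)C(F)(F)F | intermediate
14 | (2R,3R,5R,6E)-5-[(tert-butyldimethylsilyl)oxy]-3-ethenyl-8-methoxy-3,7-dimethyl-8-oxo-2-(prop-1-en-2-yl)oct-6-enoic acid | C=C[C@@](C)(C[C@@H](O[Si](C)(C)C(C)(C)C)/C=C(\C)C(=O)OC)[C@H](C(=O)O)C(C)=C | intermediate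
15 | acid chloride of 14 | C=C[C@@](C)(C[C@@H](O[Si](C)(C)C(C)(C)C)/C=C(\C)C(=O)OC)[C@H](C(=O)Cl)C(C)=C | intermediate
16 | methyl (2E,4R,6R,7R)-4-[(tert-butyldimethylsilyl)oxy]-6-ethenyl-7-formyl-2,6,8-trimethylnona-2,8-dienoate | C=C[C@@](C)(C[C@@H](O[Si](C)(C)C(C)(C)C)/C=C(\C)C(=O)OC)[C@H](C=O)C(C)=C | intermediate
17 | methyl 2-[(1R,2S,3R,4R,6R)-6-[(tert-butyldimethylsilyl)oxy]-4-ethenyl-2-hydroxy-4-methyl-3-(prop-1-en-2-yl)cyclohexyl]propanoate, both epimers at the propanoate C2 | C=C[C@@]1(C)C[C@@H](O[Si](C)(C)C(C)(C)C)[C@H](C(C)C(=O)OC)[C@@H](O)[C@@H]1C(C)=C | intermediate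
18 | lactone 19 as a mixture of C3 (C11) epimers | C=C[C@@]1(C)C[C@@H](O[Si](C)(C)C(C)(C)C)[C@H]2[C@@H](OC(=O)C2C)[C@@H]1C(C)=C | intermediate
19 | (3R,3aR,4R,6R,7R,7aS)-4-[(tert-butyldimethylsilyl)oxy]-6-ethenyl-3,6-dimethyl-7-(prop-1-en-2-yl)hexahydro-1-benzofuran-2(3H)-one | C=C[C@@]1(C)C[C@@H](O[Si](C)(C)C(C)(C)C)[C@H]2[C@@H](OC(=O)[C@@H]2C)[C@@H]1C(C)=C | intermediate
20 | (3R,3aS,4R,6R,7R,7aS)-6-ethenyl-4-hydroxy-3,6-dimethyl-7-(prop-1-en-2-yl)hexahydro-1-benzofuran-2(3H)-one | C=C[C@@]1(C)C[C@@H](O)[C@H]2[C@@H](OC(=O)[C@@H]2C)[C@@H]1C(C)=C | intermediate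
21 | methyl 2-[(4S)-2,2-dimethyl-1,3-dioxolan-4-yl]acetate | COC(=O)C[C@H]1COC(C)(C)O1 | starting material
22 | lithium enolate of 21 | COC(O[Li])=C[C@H]1COC(C)(C)O1 | intermediate
23 | methyl 3-(dimethylamino)-2-[(4S)-2,2-dimethyl-1,3-dioxolan-4-yl]propanoate, both C2 epimers | COC(=O)C(CN(C)C)[C@H]1COC(C)(C)O1 | intermediate
24 | trimethylammonium iodide of 23 | COC(=O)C(C[N+](C)(C)C)[C@H]1COC(C)(C)O1.[I-] | intermediate
25 | methyl 2-[(4S)-2,2-dimethyl-1,3-dioxolan-4-yl]prop-2-enoate | COC(=O)C(=C)[C@H]1COC(C)(C)O1 | intermediate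
26 | 2-[(4S)-2,2-dimethyl-1,3-dioxolan-4-yl]prop-2-enoic acid | OC(=O)C(=C)[C@H]1COC(C)(C)O1 | intermediate
27 | (3R,3aS,4R,6R,7R,7aS)-6-ethenyl-3,6-dimethyl-2-oxo-7-(prop-1-en-2-yl)octahydro-1-benzofuran-4-yl 2-[(4S)-2,2-dimethyl-1,3-dioxolan-4-yl]prop-2-enoate | C=C[C@@]1(C)C[C@@H](OC(=O)C(=C)[C@H]3COC(C)(C)O3)[C@H]2[C@@H](OC(=O)[C@@H]2C)[C@@H]1C(C)=C | intermediate
28 | (3R,3aS,4R,6R,7S,7aS)-6-ethenyl-7-(3-hydroxyprop-1-en-2-yl)-3,6-dimethyl-2-oxooctahydro-1-benzofuran-4-yl 2-[(4S)-2,2-dimethyl-1,3-dioxolan-4-yl]prop-2-enoate | C=C[C@@]1(C)C[C@@H](OC(=O)C(=C)[C@H]3COC(C)(C)O3)[C@H]2[C@@H](OC(=O)[C@@H]2C)[C@@H]1C(=C)CO | intermediate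
29 | (3R,3aS,4R,6R,7S,7aS)-6-ethenyl-7-(3-hydroxyprop-1-en-2-yl)-3,6-dimethyl-2-oxooctahydro-1-benzofuran-4-yl (3S)-3,4-dihydroxy-2-methylidenebutanoate | C=C[C@@]1(C)C[C@@H](OC(=O)C(=C)[C@H](O)CO)[C@H]2[C@@H](OC(=O)[C@@H]2C)[C@@H]1C(=C)CO | target

**Totals**
Total step count: 15. Longest linear sequence: 13 (steps 1–10 and 13–15); the side-chain branch is steps 11–12.

**Three steps most likely to fail** (step 9 is the riskiest)

Step 7, enantioselective Ireland–Claisen on a substrate that also carries an enoate and a silyl ether. The fallback sets out from 12 and comes back at 14. It gives up reagent control and uses the fixed C8 centre for separation. LDA and TMSCl in THF (−78 → 23 °C) give the E(O) trimethylsilyl ketene acetal F1, which rearranges through the same chair to the trimethylsilyl esters F2, an about 1:1 mixture of two diastereomers because C8 is too remote to bias the face. Hydrolysis gives 14 together with its (2S,3S,5R)-diastereomer F3; the two are diastereomers and are separated by chromatography, and 14 continues with step 8.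

Step 9, the SmI2 double ring closure (simple reduction of the hindered aldehyde, pinacol coupling or loss of the γ-silyloxy group could compete). The fallback sets out from 16 and comes back at 17. It replaces the radical closure by a polar one: an intramolecular Stetter reaction (triazolium carbene precatalyst, KHMDS, toluene) makes the same C6–C7 bond and gives the cyclohexanone keto ester F4, with C5 and C7 equilibrated to the all-equatorial arrangement. Dissolving-metal reduction (Li, NH3/THF, t-BuOH, −78 °C) gives the equatorial C6 alcohol, which is hydroxy ester 17. 17 is then lactonised and equilibrated with t-BuOK and AcOH to 19 as in step 9. The two rings then form in separate operations.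

Step 14, late SeO2 oxidation (over-oxidation to the enal, or attack at the C5–H). The fallback sets out from 27 and comes back at 28. Ene-type allylic chlorination (NaOCl, CeCl3·7H2O, CH2Cl2/H2O, 0 °C) turns the isopropenyl group into the 2-substituted allyl chloride F5; the allylic transposition gives the same constitution. Silver-assisted hydrolysis (AgBF4, acetone/H2O) then gives 28.

**Further compounds**
F1 | step 7 | E(O) trimethylsilyl ketene acetal of 12 | C=C(C)/C=C(\OC/C=C(\C)C[C@@H](O[Si](C)(C)C(C)(C)C)/C=C(\C)C(=O)OC)O[Si](C)(C)C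
F2 | step 7 | trimethylsilyl esters of 14 and of its C2,C3-diastereomer (mixture) | C=CC(C)(C[C@@H](O[Si](C)(C)C(C)(C)C)/C=C(\C)C(=O)OC)C(C(=O)O[Si](C)(C)C)C(C)=C
F3 | step 7 | (2S,3S,5R,6E)-diastereomer of acid 14 | C=C[C@](C)(C[C@@H](O[Si](C)(C)C(C)(C)C)/C=C(\C)C(=O)OC)[C@@H](C(=O)O)C(C)=C
F4 | step 9 | C6-ketone analogue of 17 (methyl 2-[6-silyloxy-4-ethenyl-4-methyl-2-oxo-3-(prop-1-en-2-yl)cyclohexyl]propanoate, ring substituents equatorial) | C=C[C@@]1(C)C[C@@H](O[Si](C)(C)C(C)(C)C)[C@H](C(C)C(=O)OC)C(=O)[C@@H]1C(C)=C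
F5 | step 14 | C15 allyl chloride analogue of 28 (3-chloroprop-1-en-2-yl in place of 3-hydroxyprop-1-en-2-yl) | C=C[C@@]1(C)C[C@@H](OC(=O)C(=C)[C@H]3COC(C)(C)O3)[C@H]2[C@@H](OC(=O)[C@@H]2C)[C@@H]1C(=C)CCl
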